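The runs were generated by integration with made-up constants, noise included.

- Start with the easy part: from 3.00 h on, J reads 4% or less in oak and cedar, far below E, so little J is left to feed E and the fraction of the charge held as E can simply shrink.

| flask | J | Q | remark | time | volume of the second phase over the first |
|---|---|---|---|---|---|
| oak | 0.25 M | 0.40 M | run made earlier |  |  |
| cedar | 0.38 M | 0.40 M | run made earlier |  |  |
| flask | 0.50 M | 0.400 M |  | 15 h | 0.25 |

| run | time / h | E / % | J / % |
|---|---|---|---|
| oak | 1.00 | 60 | 18 |
| oak | 1.33 | 63 | 7 |
| oak | 2.00 | 65 | 3 |
| oak | 3.00 | 56 | 4 |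
| oak | 5.00 | 43 | 0 |
| oak | 8.00 | 28 | 0 |
| oak | 12.0 | 15 | 3 |
| cedar | 0.667 | 39 | 39 |
| cedar | 2.00 | 53 | 4 |
| cedar | 3.00 | 50 | 0 |
| cedar | 5.00 | 35 | 0 |
| cedar | 8.00 | 24 | 0 |
| cedar | 10.0 | 18 | 0 |
| cedar | 12.0 | 16 | 0 |

(each reading ± 1.5 percentage points)

- E and G together at 15 h, in percent of the J charged
- part of the J charged that has reacted at 15 h

- what is said of E includes G
- in the second phase: Q, G; everything else is in the first
- charges count per volume of the first phase; a concentration in a rate is the amount of a species over the volume of its own phase; every rate counts per litre of the first phase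
- the numbers in the tables scatter with a standard deviation of 1.5 percentage points
- the earlier runs hold the two phases in the same ratio of volumes as the flask asked about

- Since E is counted with G, I treat their exchange as quick and follow the sum. Define the tail rate (an apparent first-order rate constant) as the logarithm of the fall in that fraction, per hour, once J has stopped feeding it.
- Oak gives 0.146 h⁻¹ and cedar 0.127 h⁻¹, so despite different charges I take their mean, 0.136 h⁻¹, as the tail rate.
- My first way to the asked fraction starts from the late readings, 15% and 16% at 12.0 h. Carried to 15 h, their mean gives 10.3%.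
- My second way starts early. At 2.00 h the readings fall from 65% in oak to 53% in cedar, and a straight line to this flask's charge gives 41.9%, which the tail rate carries to 7.11%.
- The two ways part, and the first one cheats: it lends this flask the fraction of smaller charges, while the late readings lie too close, within their scatter, to show the trend. I commit to 7.11%, and with J at 0% in cedar from 3.00 h, I expect 100% reacted.
- The forecast says 10% (from 6% to 14%), above my figure, and 98% (from 85% to 100%), noting “A side loss of higher order in J is therefore likely”.
- The flask gives 7.87% and 100%, inside both forecast ranges.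

    X ⇌ Q, rate k1*([X] - [Q]/K1) per volume of the first phase (partition coefficient = 1.80, kL = 0.00870 min⁻¹)
    J + X → E (k = 0.360 M⁻¹ min⁻¹)
    E ⇌ G, rate k3*([E] - [G]/K3) per volume of the first phase (partition coefficient = 1.00, kL = 0.00610 min⁻¹)
    E → Z (k = 0.00300 min⁻¹)
    J + E → D (k = 0.00900 M⁻¹ min⁻¹)
    2 J → L (k = 0.0160 M⁻¹ min⁻¹)

- In this flask, E reads 22.6% at 7.50 h, and the tail rate carries that to 8.15% at 15 h, beside 7.87%. The neighbouring flask is this one read at 4.0 h, with J at 0.395%; carrying 7.87% back by the tail rate gives 35.1%, and that flask reads 36.7%.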